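The earlier runs and the new flask come from a simulation from invented constants; noise was put on by code.

The loading of L on E is the same 0.05 mol% in the midnight and spring flasks. If the catalytic step were in command, both flasks should turn over equal fractions of their charge per hour. If the dissolution of E were in command and did not depend on the amount of solid, both should make equal amounts per hour.

all flasks: L 0.05 mol%; G 0.30 mM
- midnight: E 0.12 M; the very flask that is asked about, followed so far
- spring: E 0.080 M; run made earlier
- flask: E 0.12 M

| run | time / h | X / % |
|---|---|---|
| midnight | 1.33 | 1.6 |
| midnight | 2.50 | 2.0 |
| midnight | 4.00 | 4.9 |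
| midnight | 5.00 | 4.6 |
| spring | 1.00 | 0.8 |
| spring | 2.00 | 3.0 |
| spring | 5.00 | 7.6 |
| spring | 12.0 | 17.0 |

(scatter of a reading: 0.5 percentage points)

- as a solid, counted per litre of solution: E
- the numbers in the tables scatter by 0.5 percentage points (one standard deviation)
- reactions considered so far: Z + L -> X + L; E <-> Z; L + G <-> D
- at the start none of E is in solution
- what has only dissolved of E counts as not reacted

* factor on the rate of making X when 50% of the E are converted (what has only dissolved counts as not reacted) if L is charged twice over
* factor on the rate when 50% of the E are converted (what has only dissolved counts as not reacted) if L is charged at 0.005 mol% instead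

Which picture fits? Lines through the origin give the midnight flask 0.0101 h⁻¹ of its charge and the spring flask 0.0143 h⁻¹. Their ratio is 1.42, against 1.50 between the charges, so the amounts per hour, midnight over spring, stand at 1.06, a loose reading.

How much does L still count? Take my own reckoning: put the two steps in series as resistances, with the catalytic one inverse to the L charged. The reading then gives 0.147 for the toll, meaning the catalytic resistance over the dissolution resistance in the midnight flask. The toll reads as a small correction, so in this reckoning dissolution is the rate-limiting step.

With E and G as charged, the rate factor for new L is one plus the toll, over one plus the toll divided by the factor on L. Assuming the rate holds out to 50% conversion, that gives 1.07 for doubling and 0.464 at 0.005 mol%.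

The forecast says 1.06 and 0.5, the second a little above mine: “Doubling L then gains little.”

    Z + L → X + L, rate k1*[Z]*[L]/(1 + ([Z]/Km1)) (0.280 M, k = 1.20 × 10⁵ M⁻¹ h⁻¹)
    E ⇌ Z, rate k2*(cs2 - [Z]) while solid is left; crystals form when [Z] > cs2 (solubility = 5.80 mM, k = 0.220 h⁻¹)
    L + G ⇌ D (K = 2800 M⁻¹, k = 300 M⁻¹ h⁻¹)

The flask gives 1.03 and 0.674. In the flask at 12.0 h, Z is made, each step taken net, 1.00 times as fast as it is used up. The toll, a loose 0.147 as read from the runs, comes to 0.0568 when read backwards from 0.674. The spring flask holds less L, so in this reckoning its toll is larger by the ratio of charges, and the flask over spring becomes 1.03. Taking the rate of 0.00121 M h⁻¹ at 50% conversion in the flask, the spring flask should turn over 0.0147 h⁻¹ of its charge, and the line through its readings gave 0.0143 h⁻¹.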